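**Retrosynthetic overview**
- C3–C4: Evans syn aldol of the C4–C13 bis-furan aldehyde with an (S)-4-benzyl-3-(silyloxyacetyl)oxazolidinone; this is the fragment union and sets C3. The C4 carbinol is re-oxidised to the ketone at the end.
- C1–C2 and Cl: imide → Weinreb amide → methyl ketone; Evans–Tishchenko 1,3-anti reduction (C2–OH free, O4 acylated); chloride introduced with inversion gives the syn chlorohydrin.
- C11–C12: B-alkyl Suzuki coupling of the 9-BBN adduct of a vinyl bis-furan with an (E)-vinyl iodide from Negishi carboalumination (sets 10E).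
- C6: taken from (R)-citronellol (ozonolysis, iodide, acetylide homologation).
- Rings: no ring is built. Both furans are bought and joined first (furyllithium addition to 4-bromo-2-furaldehyde, then ionic deoxygenation); the chain is attached afterwards.

Assumption: commercial (R)-(+)-β-citronellol (≥97% ee) and (S)-4-benzyloxazolidin-2-one supply the absolute configuration. TBS = tert-butyldimethylsilyl, rt = room temperature.

**Step 1**
Reactants: 1 3-bromofuran; 2 4-bromofuran-2-carbaldehyde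
Product: 4 (4-bromofuran-2-yl)(furan-3-yl)methanol (racemic), via furan-3-yllithium 3 (not isolated)
Conditions: 1, n-BuLi, THF, −78 °C; then 2, −78 °C; H2O
Reagents that add atoms: none
Why: Bromine–lithium exchange at −78 °C gives 3-furyllithium without isomerisation, and its 1,2-addition to the aldehyde (organolithium carbonyl addition) is much faster than exchange with the ring bromide of 2; the carbinol centre is removed in step 2.

**Step 2**
Reactants: 4 (4-bromofuran-2-yl)(furan-3-yl)methanol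
Product: 5 4-bromo-2-(furan-3-ylmethyl)furan
Conditions: Et3SiH (3 equiv), CF3CO2H, CH2Cl2, −20 → 0 °C
Reagents that add atoms: none
Why: Ionic hydrogenation: the carbocation stabilised by both furans is trapped by hydride from the excess silane faster than it alkylates another furan.

**Step 3**
Reactants: 5 4-bromo-2-(furan-3-ylmethyl)furan
Product: 6 4-ethenyl-2-(furan-3-ylmethyl)furan
Conditions: vinylboronic acid pinacol ester, Pd(dppf)Cl2 (3 mol%), K2CO3, 1,4-dioxane/H2O, 80 °C
Reagents that add atoms: 4,4,5,5-tetramethyl-2-vinyl-1,3,2-dioxaborolane (C=CB1OC(C)(C)C(C)(C)O1)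
Why: Suzuki–Miyaura coupling of a 3-bromofuran-type bromide with a vinylboronate is standard and leaves both furans untouched.

**Step 4**
Reactants: 7 (R)-citronellol
Product: 8 tert-butyl{[(3R)-3,7-dimethyloct-6-en-1-yl]oxy}dimethylsilane
Conditions: TBSCl, imidazole, CH2Cl2, 0 °C → rt
Reagents that add atoms: tert-butyldimethylsilyl chloride (CC(C)(C)[Si](C)(C)Cl)
Why: Silyl ether protection of the primary alcohol (the future C4) so that the other chain end can be worked on.

**Step 5**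
Reactants: 8 TBS ether of (R)-citronellol
Product: 10 (4R)-6-[(tert-butyldimethylsilyl)oxy]-4-methylhexan-1-ol, via aldehyde 9 (not isolated)
Conditions: O3, CH2Cl2/MeOH, −78 °C; then NaBH4, −78 °C → rt
Reagents that add atoms: ozone ([O-][O+]=O)
Why: Ozonolysis of the only alkene with reductive NaBH4 work-up gives the primary alcohol directly; the stereocentre is remote and untouched.

**Step 6**
Reactants: 10 (4R)-6-[(tert-butyldimethylsilyl)oxy]-4-methylhexan-1-ol
Product: 11 tert-butyl{[(3R)-6-iodo-3-methylhexyl]oxy}dimethylsilane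
Conditions: I2, PPh3, imidazole, CH2Cl2, 0 °C → rt
Reagents that add atoms: iodine (II)
Why: Appel-type (Garegg–Samuelsson) iodination of an unhindered primary alcohol under conditions that keep the silyl ether.

**Step 7**
Reactants: 11 tert-butyl{[(3R)-6-iodo-3-methylhexyl]oxy}dimethylsilane
Product: 12 tert-butyldimethyl{[(3R)-3-methyloct-7-yn-1-yl]oxy}silane
Conditions: LiC≡CH·H2NCH2CH2NH2, DMSO, 15 °C → rt
Reagents that add atoms: lithium acetylide–ethylenediamine complex ([Li]C#C.NCCN)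
Why: SN2 alkylation of lithium acetylide by a primary iodide in DMSO gives the terminal alkyne that carries C10 and C11.

**Step 8**
Reactants: 12 tert-butyldimethyl{[(3R)-3-methyloct-7-yn-1-yl]oxy}silane
Product: 14 tert-butyl{[(3R,7E)-8-iodo-3,7-dimethyloct-7-en-1-yl]oxy}dimethylsilane, via alkenylalane 13 (not isolated)
Conditions: AlMe3, Cp2ZrCl2 (25 mol%), CH2Cl2, 0 °C → rt; then I2, THF, −30 → 0 °C
Reagents that add atoms: trimethylaluminium (C[Al](C)C); iodine (II)
Why: Negishi zirconium-catalysed carboalumination adds Me and Al syn with Al on the terminal carbon, and iodinolysis with retention gives only the (E)-2-methyl-1-iodoalkene.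

**Step 9**
Reactants: 6 4-ethenyl-2-(furan-3-ylmethyl)furan; 14 (E)-vinyl iodide
Product: 16 tert-butyl{[(3R,7E)-10-[5-(furan-3-ylmethyl)furan-3-yl]-3,7-dimethyldec-7-en-1-yl]oxy}dimethylsilane, via B-alkyl-9-BBN 15 (not isolated)
Conditions: 6, 9-BBN, THF, 0 °C → rt; then 14, Pd(dppf)Cl2 (5 mol%), AsPh3, Cs2CO3, DMF/H2O, rt
Reagents that add atoms: none
Why: Anti-Markovnikov hydroboration of the vinyl group followed by B-alkyl Suzuki–Miyaura coupling, which proceeds with retention at the vinyl iodide and so fixes the 10E alkene.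

**Step 10**
Reactants: 16 coupled TBS ether
Product: 17 (3R,7E)-10-[5-(furan-3-ylmethyl)furan-3-yl]-3,7-dimethyldec-7-en-1-ol
Conditions: Bu4NF, THF, 0 °C → rt
Reagents that add atoms: none
Why: Fluoride desilylation of a primary TBS ether; nothing else in the molecule is fluoride-sensitive.

**Step 11**
Reactants: 17 (3R,7E)-10-[5-(furan-3-ylmethyl)furan-3-yl]-3,7-dimethyldec-7-en-1-ol
Product: 18 (3R,7E)-10-[5-(furan-3-ylmethyl)furan-3-yl]-3,7-dimethyldec-7-enal
Conditions: Dess–Martin periodinane, NaHCO3, CH2Cl2, 0 °C → rt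
Reagents that add atoms: none
Why: Dess–Martin oxidation is mild enough for furans and the trisubstituted alkene, and the β-stereocentre cannot epimerise.

**Step 12**
Reactants: 19 glycolic acid
Product: 21 2-[(tert-butyldimethylsilyl)oxy]acetic acid, via bis-silyl ester 20 (not isolated)
Conditions: TBSCl (2.2 equiv), imidazole, DMF, rt; then K2CO3 (cat.), MeOH/H2O, rt; aq. citric acid
Reagents that add atoms: tert-butyldimethylsilyl chloride (CC(C)(C)[Si](C)(C)Cl)
Why: Exhaustive silylation followed by selective solvolysis of the much more labile silyl ester leaves the silyl ether acid.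

**Step 13**
Reactants: 21 2-[(tert-butyldimethylsilyl)oxy]acetic acid; 22 (S)-4-benzyloxazolidin-2-one
Product: 24 (S)-4-benzyl-3-{2-[(tert-butyldimethylsilyl)oxy]acetyl}oxazolidin-2-one, via mixed pivalic anhydride 23 (not isolated)
Conditions: t-BuCOCl, Et3N, THF, −20 → 0 °C; then 22, LiCl, 0 °C → rt
Reagents that add atoms: none
Why: N-acylation through the mixed pivalic anhydride (LiCl/Et3N protocol); the oxazolidinone attacks the less hindered glycolyl carbonyl.

**Step 14**
Reactants: 24 (S)-4-benzyl-3-{2-[(tert-butyldimethylsilyl)oxy]acetyl}oxazolidin-2-one; 18 aldehyde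
Product: 26 (S)-4-benzyl-3-[(2S,3R,5R,9E)-2-[(tert-butyldimethylsilyl)oxy]-12-[5-(furan-3-ylmethyl)furan-3-yl]-3-hydroxy-5,9-dimethyldodec-9-enoyl]oxazolidin-2-one, via boron enolate 25 (not isolated)
Conditions: 24 (1.3 equiv), Bu2BOTf, Et3N, CH2Cl2, −78 → 0 °C; then 18, −78 → 0 °C; pH 7 buffer, MeOH, H2O2, 0 °C
Reagents that add atoms: none
Why: Evans syn aldol: the Z(O)-dibutylboron enolate reacts through a Zimmerman–Traxler chair on the face away from the benzyl group, giving the 2S,3R adduct and so setting C3 of the target (the new C4 carbinol is temporary).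

**Step 15**
Reactants: 26 aldol adduct
Product: 27 (2S,3R,5R,9E)-2-[(tert-butyldimethylsilyl)oxy]-12-[5-(furan-3-ylmethyl)furan-3-yl]-3-hydroxy-N-methoxy-N,5,9-trimethyldodec-9-enamide
Conditions: MeNHOMe·HCl, AlMe3, CH2Cl2, −10 → 0 °C
Reagents that add atoms: N,O-dimethylhydroxylamine hydrochloride (CNOC.Cl)
Why: Weinreb transamidation of the imide, assisted by the free β-hydroxyl, cleaves the auxiliary at the exocyclic carbonyl without epimerising C2 of the acyl chain.

**Step 16**
Reactants: 27 Weinreb amide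
Product: 28 (3S,4R,6R,10E)-3-[(tert-butyldimethylsilyl)oxy]-13-[5-(furan-3-ylmethyl)furan-3-yl]-4-hydroxy-6,10-dimethyltridec-10-en-2-one
Conditions: MeMgBr (3.5 equiv), THF, −20 → 0 °C; aq. NH4Cl
Reagents that add atoms: methylmagnesium bromide (C[Mg]Br)
Why: Weinreb ketone synthesis: the chelated tetrahedral adduct survives until the quench, so only one methyl (C1) adds and C3 is not epimerised.

**Step 17**
Reactants: 28 β-hydroxy methyl ketone
Product: 29 (2R,3R,4R,6R,10E)-3-[(tert-butyldimethylsilyl)oxy]-13-[5-(furan-3-ylmethyl)furan-3-yl]-2-hydroxy-6,10-dimethyltridec-10-en-4-yl propanoate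
Conditions: EtCHO (6 equiv), SmI2 (30 mol%), THF, −10 °C
Reagents that add atoms: propanal (CCC=O)
Why: Evans–Tishchenko reduction: the samarium-bound hemiacetal at O4 delivers hydride intramolecularly through a chair transition state, giving C2–OH 1,3-anti to C4 (2R, hence 2,3-anti) and leaving O4 as the propanoate, so the two hydroxyls are differentiated in the same step.

**Step 18**
Reactants: 29 hydroxy propanoate
Product: 30 (2S,3S,4R,6R,10E)-3-[(tert-butyldimethylsilyl)oxy]-2-chloro-13-[5-(furan-3-ylmethyl)furan-3-yl]-6,10-dimethyltridec-10-en-4-yl propanoate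
Conditions: CCl4, (n-C8H17)3P, toluene, 65 °C
Reagents that add atoms: tetrachloromethane (ClC(Cl)(Cl)Cl)
Why: Appel-type (Hooz) deoxychlorination: chloride displaces the alkoxyphosphonium by SN2 with inversion, turning the (2R)-carbinol into the (2S)-chloride syn to O3 under neutral conditions.

**Step 19**
Reactants: 30 chloro propanoate
Product: 31 (2S,3S,4R,6R,10E)-3-[(tert-butyldimethylsilyl)oxy]-2-chloro-13-[5-(furan-3-ylmethyl)furan-3-yl]-6,10-dimethyltridec-10-en-4-ol
Conditions: i-Bu2AlH (2.5 equiv), CH2Cl2, −78 °C; aq. KNaC4H4O6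
Reagents that add atoms: none
Why: Reductive ester cleavage at −78 °C frees O4–H without base, so there is no silyl migration and no displacement or elimination of the chloride.

**Step 20**
Reactants: 31 chloro alcohol
Product: 32 (2S,3S,6R,10E)-3-[(tert-butyldimethylsilyl)oxy]-2-chloro-13-[5-(furan-3-ylmethyl)furan-3-yl]-6,10-dimethyltridec-10-en-4-one
Conditions: Dess–Martin periodinane, NaHCO3, CH2Cl2, 0 °C → rt
Reagents that add atoms: none
Why: Buffered Dess–Martin oxidation installs the C4 ketone (removing the temporary C4 centre) without enolising C3 or eliminating HCl.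

**Step 21**
Reactants: 32 silyl-protected chloro ketone
Product: 33 (2S,3S,6R,10E)-2-chloro-13-[5-(furan-3-ylmethyl)furan-3-yl]-3-hydroxy-6,10-dimethyltridec-10-en-4-one
Conditions: HF·pyridine, pyridine, THF, 0 °C → rt
Reagents that add atoms: none
Why: Buffered fluoride desilylation is mildly acidic, so the base-sensitive α-hydroxy-β-chloro ketone and the acid-sensitive furans both survive.

**Compound list**
1 | 3-bromofuran | Brc1ccoc1 | starting material
2 | 4-bromofuran-2-carbaldehyde | O=Cc1cc(Br)co1 | starting material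
3 | furan-3-yllithium | [Li]c1ccoc1 | intermediate
4 | (4-bromofuran-2-yl)(furan-3-yl)methanol (racemic) | OC(c1ccoc1)c1cc(Br)co1 | intermediate
5 | 4-bromo-2-(furan-3-ylmethyl)furan | Brc1coc(Cc2ccoc2)c1 | intermediate
6 | 4-ethenyl-2-(furan-3-ylmethyl)furan | C=Cc1coc(Cc2ccoc2)c1 | intermediate
7 | (R)-citronellol, (3R)-3,7-dimethyloct-6-en-1-ol | CC(C)=CCC[C@@H](C)CCO | starting material
8 | tert-butyl{[(3R)-3,7-dimethyloct-6-en-1-yl]oxy}dimethylsilane | CC(C)=CCC[C@@H](C)CCO[Si](C)(C)C(C)(C)C | intermediate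
9 | (4R)-6-[(tert-butyldimethylsilyl)oxy]-4-methylhexanal | O=CCC[C@@H](C)CCO[Si](C)(C)C(C)(C)C | intermediate
10 | (4R)-6-[(tert-butyldimethylsilyl)oxy]-4-methylhexan-1-ol | OCCC[C@@H](C)CCO[Si](C)(C)C(C)(C)C | intermediate
11 | tert-butyl{[(3R)-6-iodo-3-methylhexyl]oxy}dimethylsilane | ICCC[C@@H](C)CCO[Si](C)(C)C(C)(C)C | intermediate
12 | tert-butyldimethyl{[(3R)-3-methyloct-7-yn-1-yl]oxy}silane | C#CCCC[C@@H](C)CCO[Si](C)(C)C(C)(C)C | intermediate
13 | dimethyl[(1E,6R)-8-[(tert-butyldimethylsilyl)oxy]-2,6-dimethyloct-1-en-1-yl]alumane | C/C(=C\[Al](C)C)CCC[C@@H](C)CCO[Si](C)(C)C(C)(C)C | intermediate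
14 | tert-butyl{[(3R,7E)-8-iodo-3,7-dimethyloct-7-en-1-yl]oxy}dimethylsilane | C/C(=C\I)CCC[C@@H](C)CCO[Si](C)(C)C(C)(C)C | intermediate
15 | 9-{2-[5-(furan-3-ylmethyl)furan-3-yl]ethyl}-9-borabicyclo[3.3.1]nonane | C(Cc1coc(Cc2ccoc2)c1)B1C2CCCC1CCC2 | intermediate
16 | tert-butyl{[(3R,7E)-10-[5-(furan-3-ylmethyl)furan-3-yl]-3,7-dimethyldec-7-en-1-yl]oxy}dimethylsilane | C/C(=C\CCc1coc(Cc2ccoc2)c1)CCC[C@@H](C)CCO[Si](C)(C)C(C)(C)C | intermediate
17 | (3R,7E)-10-[5-(furan-3-ylmethyl)furan-3-yl]-3,7-dimethyldec-7-en-1-ol | C/C(=C\CCc1coc(Cc2ccoc2)c1)CCC[C@@H](C)CCO | intermediate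
18 | (3R,7E)-10-[5-(furan-3-ylmethyl)furan-3-yl]-3,7-dimethyldec-7-enal | C/C(=C\CCc1coc(Cc2ccoc2)c1)CCC[C@@H](C)CC=O | intermediate
19 | glycolic acid | OCC(O)=O | starting material
20 | tert-butyldimethylsilyl 2-[(tert-butyldimethylsilyl)oxy]acetate | CC(C)(C)[Si](C)(C)OCC(=O)O[Si](C)(C)C(C)(C)C | intermediate
21 | 2-[(tert-butyldimethylsilyl)oxy]acetic acid | CC(C)(C)[Si](C)(C)OCC(O)=O | intermediate
22 | (S)-4-benzyloxazolidin-2-one | O=C1N[C@@H](Cc2ccccc2)CO1 | starting material
23 | 2-[(tert-butyldimethylsilyl)oxy]acetic pivalic anhydride | CC(C)(C)C(=O)OC(=O)CO[Si](C)(C)C(C)(C)C | intermediate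
24 | (S)-4-benzyl-3-{2-[(tert-butyldimethylsilyl)oxy]acetyl}oxazolidin-2-one | CC(C)(C)[Si](C)(C)OCC(=O)N1[C@@H](Cc2ccccc2)COC1=O | intermediate
25 | (S)-4-benzyl-3-{(Z)-2-[(tert-butyldimethylsilyl)oxy]-1-[(dibutylboranyl)oxy]ethenyl}oxazolidin-2-one | CCCCB(CCCC)O/C(=C\O[Si](C)(C)C(C)(C)C)N1[C@@H](Cc2ccccc2)COC1=O | intermediate
26 | (S)-4-benzyl-3-[(2S,3R,5R,9E)-2-[(tert-butyldimethylsilyl)oxy]-12-[5-(furan-3-ylmethyl)furan-3-yl]-3-hydroxy-5,9-dimethyldodec-9-enoyl]oxazolidin-2-one | C/C(=C\CCc1coc(Cc2ccoc2)c1)CCC[C@@H](C)C[C@@H](O)[C@H](O[Si](C)(C)C(C)(C)C)C(=O)N1[C@@H](Cc2ccccc2)COC1=O | intermediate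
27 | (2S,3R,5R,9E)-2-[(tert-butyldimethylsilyl)oxy]-12-[5-(furan-3-ylmethyl)furan-3-yl]-3-hydroxy-N-methoxy-N,5,9-trimethyldodec-9-enamide | C/C(=C\CCc1coc(Cc2ccoc2)c1)CCC[C@@H](C)C[C@@H](O)[C@H](O[Si](C)(C)C(C)(C)C)C(=O)N(C)OC | intermediate
28 | (3S,4R,6R,10E)-3-[(tert-butyldimethylsilyl)oxy]-13-[5-(furan-3-ylmethyl)furan-3-yl]-4-hydroxy-6,10-dimethyltridec-10-en-2-one | C/C(=C\CCc1coc(Cc2ccoc2)c1)CCC[C@@H](C)C[C@@H](O)[C@H](O[Si](C)(C)C(C)(C)C)C(C)=O | intermediate
29 | (2R,3R,4R,6R,10E)-3-[(tert-butyldimethylsilyl)oxy]-13-[5-(furan-3-ylmethyl)furan-3-yl]-2-hydroxy-6,10-dimethyltridec-10-en-4-yl propanoate | C/C(=C\CCc1coc(Cc2ccoc2)c1)CCC[C@@H](C)C[C@@H](OC(=O)CC)[C@H](O[Si](C)(C)C(C)(C)C)[C@@H](C)O | intermediate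
30 | (2S,3S,4R,6R,10E)-3-[(tert-butyldimethylsilyl)oxy]-2-chloro-13-[5-(furan-3-ylmethyl)furan-3-yl]-6,10-dimethyltridec-10-en-4-yl propanoate | C/C(=C\CCc1coc(Cc2ccoc2)c1)CCC[C@@H](C)C[C@@H](OC(=O)CC)[C@H](O[Si](C)(C)C(C)(C)C)[C@H](C)Cl | intermediate
31 | (2S,3S,4R,6R,10E)-3-[(tert-butyldimethylsilyl)oxy]-2-chloro-13-[5-(furan-3-ylmethyl)furan-3-yl]-6,10-dimethyltridec-10-en-4-ol | C/C(=C\CCc1coc(Cc2ccoc2)c1)CCC[C@@H](C)C[C@@H](O)[C@H](O[Si](C)(C)C(C)(C)C)[C@H](C)Cl | intermediate
32 | (2S,3S,6R,10E)-3-[(tert-butyldimethylsilyl)oxy]-2-chloro-13-[5-(furan-3-ylmethyl)furan-3-yl]-6,10-dimethyltridec-10-en-4-one | C/C(=C\CCc1coc(Cc2ccoc2)c1)CCC[C@@H](C)CC(=O)[C@H](O[Si](C)(C)C(C)(C)C)[C@H](C)Cl | intermediate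
33 | (2S,3S,6R,10E)-2-chloro-13-[5-(furan-3-ylmethyl)furan-3-yl]-3-hydroxy-6,10-dimethyltridec-10-en-4-one (CNP0209639.1) | C/C(=C\CCc1coc(Cc2ccoc2)c1)CCC[C@@H](C)CC(=O)[C@H](O)[C@H](C)Cl | target

**Totals**
Total step count: 21.
Longest linear sequence: 16 steps, from 7 to 33 (steps 4–11, then 14–21).

**Three steps most likely to fail**

Step 17 (Evans–Tishchenko on an α-silyloxy β-hydroxy ketone; risks are retro-aldol, acyl or silyl migration and slow turnover). The fallback sets out from 28 and comes back to the route at 31. Hydroxyl-directed Evans–Saksena reduction of 28 (Me4NBH(OAc)3, MeCN/AcOH, −30 °C) gives the 2,4-anti diol (2R,3R,4R,6R,10E)-3-[(tert-butyldimethylsilyl)oxy]-13-[5-(furan-3-ylmethyl)furan-3-yl]-6,10-dimethyltridec-10-ene-2,4-diol F3. MeC(OMe)3 with catalytic pyridinium p-toluenesulfonate closes it to the 2-methoxy-2-methyl-1,3-dioxane bridging O2 and O4 (cyclic orthoacetate) F4. Me3SiCl in CH2Cl2 at 0 °C ionises this to the dioxanylium ion, which chloride should open at the less hindered, methyl-bearing C2 with inversion, giving (2S,3S,4R,6R,10E)-3-[(tert-butyldimethylsilyl)oxy]-2-chloro-13-[5-(furan-3-ylmethyl)furan-3-yl]-6,10-dimethyltridec-10-en-4-yl acetate F5. i-Bu2AlH at −78 °C then removes the acetate to give 31. This path also replaces steps 18 and 19; its weak point is the regioselectivity of the chloride opening, which rests on sterics only.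

Step 18 (deoxychlorination of a hindered secondary carbinol flanked by a silyloxy carbon; risks are elimination and participation of the O4 ester). The fallback sets out from 29 and comes back at 30. ClCH2SO2Cl and pyridine in CH2Cl2 at 0 °C convert 29 into the discrete sulfonate (2R,3S,4R,6R,10E)-3-[(tert-butyldimethylsilyl)oxy]-2-{[(chloromethyl)sulfonyl]oxy}-13-[5-(furan-3-ylmethyl)furan-3-yl]-6,10-dimethyltridec-10-en-4-yl propanoate F6. LiCl in DMF at 40 °C displaces it by SN2 with inversion to give 30; an isolated, highly reactive sulfonate reacts at lower temperature than the phosphonium route.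

Step 2 (acid-promoted deoxygenation of a bis-furyl carbinol; risk is oligomerisation of the furans by the furfuryl cation). The fallback sets out from 4 and comes back at 5. MnO2 in CH2Cl2 oxidises 4 to (4-bromofuran-2-yl)(furan-3-yl)methanone F1. Wolff–Kishner reduction under Huang-Minlon conditions (N2H4·H2O, KOH, diethylene glycol, 120 → 190 °C) proceeds through (4-bromofuran-2-yl)(furan-3-yl)methanone hydrazone F2, which loses nitrogen to give 5. The deoxygenation then runs under base, which furans tolerate much better than acid.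

**Further compounds**
F1 | step 2 | (4-bromofuran-2-yl)(furan-3-yl)methanone | O=C(c1ccoc1)c1cc(Br)co1
F2 | step 2 | (4-bromofuran-2-yl)(furan-3-yl)methanone hydrazone | NN=C(c1ccoc1)c1cc(Br)co1
F3 | step 17 | (2R,3R,4R,6R,10E)-3-[(tert-butyldimethylsilyl)oxy]-13-[5-(furan-3-ylmethyl)furan-3-yl]-6,10-dimethyltridec-10-ene-2,4-diol | C/C(=C\CCc1coc(Cc2ccoc2)c1)CCC[C@@H](C)C[C@@H](O)[C@H](O[Si](C)(C)C(C)(C)C)[C@@H](C)O
F4 | step 17 | cyclic orthoacetate of F3: 2-methoxy-2-methyl-1,3-dioxane across O2 and O4, orthoester carbon as a mixture, other centres as in F3 | C/C(=C\CCc1coc(Cc2ccoc2)c1)CCC[C@@H](C)C[C@H]1OC(C)(OC)O[C@H](C)[C@H]1O[Si](C)(C)C(C)(C)C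
F5 | step 17 | (2S,3S,4R,6R,10E)-3-[(tert-butyldimethylsilyl)oxy]-2-chloro-13-[5-(furan-3-ylmethyl)furan-3-yl]-6,10-dimethyltridec-10-en-4-yl acetate | C/C(=C\CCc1coc(Cc2ccoc2)c1)CCC[C@@H](C)C[C@@H](OC(C)=O)[C@H](O[Si](C)(C)C(C)(C)C)[C@H](C)Cl
F6 | step 18 | (2R,3S,4R,6R,10E)-3-[(tert-butyldimethylsilyl)oxy]-2-{[(chloromethyl)sulfonyl]oxy}-13-[5-(furan-3-ylmethyl)furan-3-yl]-6,10-dimethyltridec-10-en-4-yl propanoate | C/C(=C\CCc1coc(Cc2ccoc2)c1)CCC[C@@H](C)C[C@@H](OC(=O)CC)[C@H](O[Si](C)(C)C(C)(C)C)[C@@H](C)OS(=O)(=O)CCl
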